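The earlier runs and the new flask stem from a simulated flask with constants of no real substance.

Electrophile is left over in the delta run at 5.00 h, 56% of its charge, yet from 2.00 h on the target gains just 8 percentage points.

| flask | electrophile | nucleophile | free base | scavenger | remark | time |
|---|---|---|---|---|---|---|
| delta | 0.10 M | 0.060 M | 0.12 M | 0.12 M | run made earlier |  |
| epsilon | 0.10 M | 0.14 M | 0.12 M | 0.12 M | run made earlier |  |
| alpha | 0.20 M | 0.090 M | 0.12 M | 0.12 M | run made earlier |  |
| flask | 0.10 M | 0.0900 M | 0.120 M | 0.120 M |  | 8.0 h |

| run | time / h | electrophile / % | target / % |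
|---|---|---|---|
| delta | 0.417 | 74 | 15 |
| delta | 0.667 | 63 | 19 |
| delta | 0.833 | 66 | 22 |
| delta | 1.33 | 62 | 24 |
| delta | 2.00 | 54 | 27 |
| delta | 3.00 | 61 | 30 |
| delta | 5.00 | 56 | 35 |
| epsilon | 0.250 | 64 | 20 |
| epsilon | 0.667 | 48 | 40 |
| epsilon | 1.33 | 39 | 52 |
| epsilon | 2.00 | 35 | 59 |
| epsilon | 3.00 | 28 | 65 |
| epsilon | 4.00 | 29 | 72 |
| epsilon | 5.00 | 22 | 70 |
| alpha | 0.417 | 67 | 16 |
| alpha | 1.33 | 64 | 24 |
| alpha | 2.00 | 63 | 25 |
| alpha | 3.00 | 60 | 24 |
| alpha | 5.00 | 58 | 31 |

(scatter of a reading: 1.5 percentage points)

- what has gone from electrophile into another species counts as reacted, even if it can come back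
- the earlier runs do not show how much of nucleophile is bound; that part of a forecast is a guess

- part of the electrophile that has reacted at 8.0 h
- share of free nucleophile in free nucleophile and protonated nucleophile together, at 8.0 h

If the acid from each coupling protonates a second nucleophile, the rate of nucleophile loss divided by the rate of target formation is 2. Time then drops out, and the burst ends at the stall yield: the nucleophile charged, divided by 2, per electrophile charged. The target readings slow near this value: delta 30.0% against a reading of 30% at 3.00 h, epsilon 70.0% against 65% at 3.00 h, alpha 22.5% against 25% at 2.00 h. In the flask, the nucleophile charged is less than the electrophile charged, which makes it the limiting reagent, and the stall yield is 45.0%, with a slow tail to follow.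

The forecast gives 63% reacted and 30% free, holding that “each coupling releases acid that ties up a second nucleophile as its protonated form”.

The flask gives 63.8% reacted and 15.0% free, so the forecast is close on the reacted part and 15 points high on the free share.

    electrophile + nucleophile → acid set free + target (k = 0.00260 M⁻¹ s⁻¹)
    nucleophile + acid set free ⇌ protonated nucleophile, settled at all times (K = 8500 M⁻¹)
    acid set free + free base ⇌ salt of the base (K = 9.10 M⁻¹, k = 0.00600 M⁻¹ s⁻¹)
    nucleophile + acid set free ⇌ idle adduct, settled at all times (K = 22.0 M⁻¹)
    acid set free + scavenger → scavenged by-product (k = 0.0150 M⁻¹ s⁻¹)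
    electrophile ⇌ dormant form (K = 0.230, k = 0.00270 s⁻¹)

The flask's target stands at 47.2% at 4.00 h and at 55.4% at 8.00 h, which is 10 points above the stall yield. In the flask, the coupling's half-life for nucleophile, 1.3 h at 0.751 h, is short against the 8.0 h of the run, while the scavenging step's half-life for scavenger, 19 h at 8.00 h, is longer than the run, and 0.0293 M of protonated nucleophile stands in the flask at 8.00 h.

In the neighbouring flask with 0.036 M of nucleophile, the stall yield is 18.0%. The computed target there is 26.9% at 8.00 h, with 40.6% of the electrophile reacted.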